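## Retrosynthetic overview

- The target (C3 is R) comes from its C8 methoxymethyl (MOM) ether by acetal cleavage. Ring A (benzene) is bought; ring B (the δ-lactone) is the only ring formed, in the key step.
- Ring B is opened by excising CO2: cutting O2–C3 and C1–C8a gives CO2 and an acyclic (S)-configured 2-iodoaryl secondary tosylate. The (S) centre becomes (R)-C3 by inversion.
- Enabling feature: C8a of ring A lies between C8 (oxygen-bearing) and C4a (bearing the C4–C3 arm). The two flanking groups steer a metal to C8a, and a carboxylate there stands six atoms from C3 (O2–C1–C8a–C4a–C4–C3), set up for 6-exo-tet closure.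
- The iodo tosylate comes from the homobenzylic alcohol by directed metalation/iodination at the future C8a and sulfonylation. The alcohol comes from (R)-epichlorohydrin as the C4–C3–C1' linchpin, opened first by an aryl Grignard reagent and then by a (Z)-alkenyl Grignard reagent.
- The Z-alkene comes from Lindlar reduction of the alkyne made from dec-1-yne and 1-bromo-4-chlorobutane.

Key step: step 8

## Route

Step 1
Reactants: 1 dec-1-yne; 2 1-bromo-4-chlorobutane
Product: 4 1-chlorotetradec-5-yne, via lithium dec-1-yn-1-ide 3 (not isolated)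
Conditions: n-BuLi, THF, −78 °C; then 2, DMPU, −78 °C → rt
Reagents that add atoms: none
Why: Acetylide SN2 alkylation should take place only at the C–Br end because bromide is displaced far faster than chloride, which leaves the chloride as the handle for the later Grignard reagent.

Step 2
Reactants: 4 1-chlorotetradec-5-yne
Product: 5 (5Z)-1-chlorotetradec-5-ene
Conditions: H2 (1 atm), Pd/CaCO3 poisoned with Pb(OAc)2 (Lindlar catalyst), quinoline, hexane, rt
Reagents that add atoms: none
Why: Lindlar semi-hydrogenation adds H2 syn to the alkyne and should stop at the Z-alkene, the primary chloride being inert.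

Step 3
Reactants: 6 3-bromophenol
Product: 7 1-bromo-3-(methoxymethoxy)benzene
Conditions: MOMCl, iPr2NEt, CH2Cl2, 0 °C → rt
Reagents that add atoms: chloromethyl methyl ether (MOMCl), COCCl
Why: Williamson-type O-alkylation of the phenol installs the MOM ether, which survives the organometallic steps and later serves as the ortho-directing group.

Step 4
Reactants: 7 1-bromo-3-(methoxymethoxy)benzene; 8 (R)-epichlorohydrin
Product: 11 (2R)-2-[3-(methoxymethoxy)benzyl]oxirane, via aryl Grignard reagent 9 (not isolated), via chlorohydrin alkoxide 10 (not isolated)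
Conditions: Mg, THF, rt; CuI (10 mol%), 8, THF, −40 → −10 °C; then 3 M NaOH aq., rt
Reagents that add atoms: none
Why: Copper-catalysed Grignard opening of the epoxide at its CH2 terminus followed by Williamson ring closure of the chlorohydrin alkoxide should give the benzyl epoxide, and the stereocentre of 8 is never touched, so its configuration is carried over unchanged.

Step 5
Reactants: 5 (5Z)-1-chlorotetradec-5-ene; 11 (2R)-2-[3-(methoxymethoxy)benzyl]oxirane
Product: 13 (2S,8Z)-1-[3-(methoxymethoxy)phenyl]heptadec-8-en-2-ol, via alkenyl Grignard reagent 12 (not isolated)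
Conditions: 5, Mg (I2-activated), THF, 50 °C; then CuI (10 mol%), 11, THF, −30 → 0 °C; aq. NH4Cl
Reagents that add atoms: none
Why: Copper-catalysed Grignard opening of the terminal epoxide at CH2 should complete the side chain with the carbinol centre unchanged in space (the descriptor becomes S only because the CIP priorities change).

Step 6
Reactants: 13 (2S,8Z)-1-[3-(methoxymethoxy)phenyl]heptadec-8-en-2-ol
Product: 15 (2S,8Z)-1-[2-iodo-3-(methoxymethoxy)phenyl]heptadec-8-en-2-ol, via dilithio species 14 (not isolated)
Conditions: n-BuLi (2.5 equiv), TMEDA, Et2O, 0 °C; then ICH2CH2I, THF, −78 °C → rt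
Reagents that add atoms: 1,2-diiodoethane, ICCI
Why: Directed ortho-metalation should occur at the one ring carbon flanked by both the MOM ether and the lithium alkoxide arm (complex-induced proximity, the future C8a), and iodinolysis of the aryllithium places iodine there.

Step 7
Reactants: 15 (2S,8Z)-1-[2-iodo-3-(methoxymethoxy)phenyl]heptadec-8-en-2-ol
Product: 16 (2S,8Z)-1-[2-iodo-3-(methoxymethoxy)phenyl]heptadec-8-en-2-yl 4-methylbenzenesulfonate
Conditions: Ts2O, pyridine, DMAP (cat.), CH2Cl2, 0 °C → rt
Reagents that add atoms: p-toluenesulfonic anhydride (Ts2O), Cc1ccc(cc1)S(=O)(=O)OS(=O)(=O)c1ccc(C)cc1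
Why: O-Sulfonylation breaks no bond at the stereocentre (retention), and the chloride-free anhydride avoids substitution of the new secondary tosylate.

Step 8
Reactants: 16 (2S,8Z)-1-[2-iodo-3-(methoxymethoxy)phenyl]heptadec-8-en-2-yl 4-methylbenzenesulfonate; 17 carbon dioxide
Product: 20 (3R)-8-(methoxymethoxy)-3-[(6Z)-pentadec-6-en-1-yl]isochroman-1-one, via arylmagnesium chloride 18 (not isolated), via chloromagnesium carboxylate 19 (not isolated)
Conditions: iPrMgCl·LiCl (1.1 equiv), THF, −20 °C; CO2 (1 atm), −20 → 0 °C; volatiles removed; Cs2CO3, DMF, 45 °C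
Reagents that add atoms: none
Why: Iodine–magnesium exchange is fast at the C–I bond flanked by the chelating MOM ether and should be complete at −20 °C before the organomagnesium reagents can touch the sulfonate, and the resulting 2,6-disubstituted arylmagnesium adds to CO2 (Grignard carboxylation) to give carboxylate 19. On warming in DMF with Cs2CO3 a carboxylate oxygen displaces the secondary tosylate in an intramolecular SN2 reaction, the closest known reaction type being the caesium carboxylate inversion of secondary sulfonates and invertive lactonisation. The δ-lactone (ring B) closes in the 6-exo-tet mode, the only ring-forming path open, because attack of the aryl carbon on the same centre would need a four-membered ring and a cyclic attack on sulfur cannot reach the required in-line geometry. The C3 stereocentre is not created here but inverted: clean Walden inversion turns the (S)-sulfonate, set from (R)-epichlorohydrin, into the (R)-lactone. The step needs substitution to win over E2 toward the conjugated styrene and over halide exchange followed by a second displacement, and the weak basicity of the carboxylate, the high effective molarity of the six-membered closure and the removal of 2-iodopropane before heating should secure this.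

Step 9
Reactants: 20 (3R)-8-(methoxymethoxy)-3-[(6Z)-pentadec-6-en-1-yl]isochroman-1-one
Product: 21 (3R)-8-hydroxy-3-[(6Z)-pentadec-6-en-1-yl]isochroman-1-one (target)
Conditions: HCl (cat.), MeOH/THF, 40 °C
Reagents that add atoms: none
Why: Acid-catalysed acetal exchange should remove the MOM group, which is activated by the neighbouring lactone carbonyl, while the lactone, the Z-alkene and the C3–O bond stay intact.

## Compound list

1 | dec-1-yne | CCCCCCCCC#C | starting material
2 | 1-bromo-4-chlorobutane | ClCCCCBr | starting material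
3 | lithium dec-1-yn-1-ide | [Li]C#CCCCCCCCC | intermediate
4 | 1-chlorotetradec-5-yne | CCCCCCCCC#CCCCCCl | intermediate
5 | (5Z)-1-chlorotetradec-5-ene | CCCCCCCC/C=C\CCCCCl | intermediate
6 | 3-bromophenol | Oc1cccc(Br)c1 | starting material
7 | 1-bromo-3-(methoxymethoxy)benzene | COCOc1cccc(Br)c1 | intermediate
8 | (R)-epichlorohydrin, (2R)-2-(chloromethyl)oxirane | ClC[C@H]1CO1 | starting material
9 | [3-(methoxymethoxy)phenyl]magnesium bromide | COCOc1cccc([Mg]Br)c1 | intermediate
10 | (2R)-1-chloro-3-[3-(methoxymethoxy)phenyl]propan-2-ol (present as its alkoxide) | COCOc1cccc(C[C@@H](O)CCl)c1 | intermediate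
11 | (2R)-2-[3-(methoxymethoxy)benzyl]oxirane | COCOc1cccc(C[C@@H]2CO2)c1 | intermediate
12 | [(5Z)-tetradec-5-en-1-yl]magnesium chloride | CCCCCCCC/C=C\CCCC[Mg]Cl | intermediate
13 | (2S,8Z)-1-[3-(methoxymethoxy)phenyl]heptadec-8-en-2-ol | CCCCCCCC/C=C\CCCCC[C@H](O)Cc1cccc(OCOC)c1 | intermediate
14 | lithium (2S,8Z)-1-[2-lithio-3-(methoxymethoxy)phenyl]heptadec-8-en-2-olate | CCCCCCCC/C=C\CCCCC[C@H](O[Li])Cc1cccc(OCOC)c1[Li] | intermediate
15 | (2S,8Z)-1-[2-iodo-3-(methoxymethoxy)phenyl]heptadec-8-en-2-ol | CCCCCCCC/C=C\CCCCC[C@H](O)Cc1cccc(OCOC)c1I | intermediate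
16 | (2S,8Z)-1-[2-iodo-3-(methoxymethoxy)phenyl]heptadec-8-en-2-yl 4-methylbenzenesulfonate | CCCCCCCC/C=C\CCCCC[C@H](OS(=O)(=O)c1ccc(C)cc1)Cc2cccc(OCOC)c2I | intermediate
17 | carbon dioxide | O=C=O | starting material
18 | {2-(methoxymethoxy)-6-[(2S,8Z)-2-(tosyloxy)heptadec-8-en-1-yl]phenyl}magnesium chloride | CCCCCCCC/C=C\CCCCC[C@H](OS(=O)(=O)c1ccc(C)cc1)Cc2cccc(OCOC)c2[Mg]Cl | intermediate
19 | chloromagnesium 2-(methoxymethoxy)-6-[(2S,8Z)-2-(tosyloxy)heptadec-8-en-1-yl]benzoate | CCCCCCCC/C=C\CCCCC[C@H](OS(=O)(=O)c1ccc(C)cc1)Cc2cccc(OCOC)c2C(=O)O[Mg]Cl | intermediate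
20 | (3R)-8-(methoxymethoxy)-3-[(6Z)-pentadec-6-en-1-yl]isochroman-1-one | CCCCCCCC/C=C\CCCCC[C@@H]1Cc2cccc(OCOC)c2C(=O)O1 | intermediate
21 | (3R)-8-hydroxy-3-[(6Z)-pentadec-6-en-1-yl]isochroman-1-one | CCCCCCCC/C=C\CCCCC[C@@H]1Cc2cccc(O)c2C(=O)O1 | target

## Step count and risks

Total step count: 9. Longest linear sequence: 7 steps (3-bromophenol 6 to target 21 through steps 3–9; the chain branch through steps 1, 2, 5–9 is equally long).

Steps most likely to fail:

1. Step 8 (key step). The organomagnesium reagents may attack the sulfonate before exchange and carboxylation are complete. The ring closure may also lose stereochemical fidelity, through halide exchange at the carbinol carbon followed by a second displacement, or through E2 toward the styrene. The fallback sets out from 16 and comes back at 20, and avoids polar organometallics altogether. Hydroxycarbonylation catalysed by Pd(OAc)2 and Xantphos (CO 1 atm, H2O, K2CO3, DMF, 60 °C) proceeds by oxidative addition at the C–I bond, CO insertion and hydrolysis of the acylpalladium species. It should give 2-(methoxymethoxy)-6-[(2S,8Z)-2-(tosyloxy)heptadec-8-en-1-yl]benzoic acid F1 as its potassium salt, which should close in the same flask by the same invertive displacement to 20. The two lactone oxygens then stem from CO and water instead of CO2.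

2. Step 6. Metalation may take place at one of the other ring positions instead of the carbon between the two directing groups, or the dianion may form incompletely. The fallback sets out from 7 and comes back at 15, and fixes the ring position before the side chain is built. LiN(iPr)2 (THF, −78 °C) should deprotonate 7 at the carbon between bromine and the MOM ether, the most acidic site, to give [2-bromo-6-(methoxymethoxy)phenyl]lithium F2. Trapping with Bu3SnCl gives tributyl[2-bromo-6-(methoxymethoxy)phenyl]stannane F3. Magnesium insertion into the C–Br bond gives [3-(methoxymethoxy)-2-(tributylstannyl)phenyl]magnesium bromide F4. This is carried through the chemistry of steps 4 and 5 (CuI, 8, then NaOH; then 12 with CuI) by way of (2R)-1-chloro-3-[3-(methoxymethoxy)-2-(tributylstannyl)phenyl]propan-2-ol F5 and (2R)-2-[3-(methoxymethoxy)-2-(tributylstannyl)benzyl]oxirane F6 to (2S,8Z)-1-[3-(methoxymethoxy)-2-(tributylstannyl)phenyl]heptadec-8-en-2-ol F7. Iododestannylation (I2, CH2Cl2, 0 °C) then puts iodine at the pre-set position and gives 15.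

3. Step 5. Radical 5-exo cyclisation may occur while the hex-5-enyl-type chloride 5 is converted into Grignard reagent 12, giving cyclopentane isomers that are hard to remove. Chloride may also open the epoxide in place of carbon. The fallback sets out from 11 (using 2 and 3 of the main route) and comes back at 13, and builds the chain stepwise without an alkenyl organometallic. (4-Chlorobutyl)magnesium bromide F8 (from 2 and Mg, THF, insertion at the C–Br bond) opens 11 under CuI catalysis to give (2S)-7-chloro-1-[3-(methoxymethoxy)phenyl]heptan-2-ol F9. Alkylation of lithium decynide 3 (2.2 equiv, NaI cat., THF/DMPU, 50 °C) with the chloride of F9 gives (2S)-1-[3-(methoxymethoxy)phenyl]heptadec-8-yn-2-ol F10. Lindlar semi-hydrogenation (H2, Pd/CaCO3 poisoned with Pb(OAc)2, quinoline) then gives 13.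

Further compounds

F1 | step 8 | 2-(methoxymethoxy)-6-[(2S,8Z)-2-(tosyloxy)heptadec-8-en-1-yl]benzoic acid | CCCCCCCC/C=C\CCCCC[C@H](OS(=O)(=O)c1ccc(C)cc1)Cc2cccc(OCOC)c2C(=O)O
F2 | step 6 | [2-bromo-6-(methoxymethoxy)phenyl]lithium | COCOc1cccc(Br)c1[Li]
F3 | step 6 | tributyl[2-bromo-6-(methoxymethoxy)phenyl]stannane | CCCC[Sn](CCCC)(CCCC)c1c(Br)cccc1OCOC
F4 | step 6 | [3-(methoxymethoxy)-2-(tributylstannyl)phenyl]magnesium bromide | CCCC[Sn](CCCC)(CCCC)c1c([Mg]Br)cccc1OCOC
F5 | step 6 | (2R)-1-chloro-3-[3-(methoxymethoxy)-2-(tributylstannyl)phenyl]propan-2-ol | CCCC[Sn](CCCC)(CCCC)c1c(C[C@@H](O)CCl)cccc1OCOC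
F6 | step 6 | (2R)-2-[3-(methoxymethoxy)-2-(tributylstannyl)benzyl]oxirane | CCCC[Sn](CCCC)(CCCC)c1c(C[C@@H]2CO2)cccc1OCOC
F7 | step 6 | (2S,8Z)-1-[3-(methoxymethoxy)-2-(tributylstannyl)phenyl]heptadec-8-en-2-ol | CCCCCCCC/C=C\CCCCC[C@H](O)Cc1cccc(OCOC)c1[Sn](CCCC)(CCCC)CCCC
F8 | step 5 | (4-chlorobutyl)magnesium bromide | ClCCCC[Mg]Br
F9 | step 5 | (2S)-7-chloro-1-[3-(methoxymethoxy)phenyl]heptan-2-ol | ClCCCCC[C@H](O)Cc1cccc(OCOC)c1
F10 | step 5 | (2S)-1-[3-(methoxymethoxy)phenyl]heptadec-8-yn-2-ol | CCCCCCCCC#CCCCCC[C@H](O)Cc1cccc(OCOC)c1
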